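**Retrosynthetic overview**

1. Target 14 ⇐ bis-silyl ether 13 (fluoride); 13 ⇐ primary iodide 9 + syringyl Grignard reagent 12 (C7'–aryl bond, copper-catalysed sp3–sp2 coupling).
2. 9 ⇐ alcohol 8 ⇐ diol 7. The C7 benzylic oxygen is removed by hydrogenolysis before the coupling, because a C7 alkoxide 1,4 to the C7' iodide would close to a tetrahydrofuran; the guaiacyl phenol is therefore carried as a hydrogenolysis-stable triisopropylsilyl ether.
3. Feature: the chain C7–C8(CH3)–C8'(CH3)–C7' with its meso-type (8R,8'S) methyl pair is a cis-3,4-dimethylcyclobutene cut at its C=C bond (7 ⇐ ozonolysis/NaBH4 of 5). The aryl-bearing ring carbon is the guaiacyl benzylic C7; the CH ring carbon is C7'.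
4. 5 ⇐ guaiacyl acetylene 3 + (Z)-but-2-ene 4 by enantioselective cobalt-catalysed [2+2] cycloaddition (forms C7–C8 and C7'–C8'); 3 ⇐ vanillin 1.
5. Ring order: both arenes are bought; the only ring made is the four-membered carbocycle (step 3), opened again in step 4.

Key step: step 3

Assumption: lignan numbering is used (C7/C8 on the guaiacyl half, C7'/C8' on the syringyl half), the target being (8R,8'S); (S,S)-BDPP is written as the working ligand, and the antipode that delivers (3S,4S)-5 is to be fixed by experiment.

**Route**

Step 1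
Reactants: 1 vanillin
Product: 2 3-methoxy-4-(triisopropylsilyloxy)benzaldehyde
Conditions: TIPSCl, imidazole, DMF, rt
Reagents that add atoms: chlorotriisopropylsilane (TIPSCl), CC(C)[Si](Cl)(C(C)C)C(C)C
Why: Imidazole-assisted O-silylation of the phenol; the triisopropylsilyl ether is chosen because, unlike a benzyl ether, it survives the benzylic hydrogenolysis of step 5 and the Grignard coupling of step 8.

Step 2
Reactants: 2 3-methoxy-4-(triisopropylsilyloxy)benzaldehyde
Product: 3 (4-ethynyl-2-methoxyphenoxy)triisopropylsilane
Conditions: TMSCHN2, LDA, THF, −78 °C; then 2, −78 °C → rt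
Reagents that add atoms: (trimethylsilyl)diazomethane, C[Si](C)(C)C=[N+]=[N-]
Why: Colvin rearrangement, in which lithiated trimethylsilyldiazomethane adds to the aldehyde, Peterson-type loss of lithium trimethylsilanolate gives a diazoalkene, and loss of N2 with 1,2-hydrogen shift in the alkylidene carbene gives the terminal alkyne, avoiding the K2CO3/MeOH of the Ohira–Bestmann variant that would cleave an aryl silyl ether para to a formyl group.

Step 3
Reactants: 3 (4-ethynyl-2-methoxyphenoxy)triisopropylsilane and 4 (Z)-but-2-ene
Product: 5 {4-[(3S,4S)-3,4-dimethylcyclobut-1-en-1-yl]-2-methoxyphenoxy}triisopropylsilane (cis-dimethyl)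
Conditions: CoBr2[(S,S)-BDPP] (10 mol%), Zn (50 mol%), NaB[3,5-(CF3)2C6H3]4 (15 mol%), 4 (10 equiv., condensed), CH2Cl2, sealed tube, rt; 3 added by syringe pump
Reagents that add atoms: none
Why: Proposed new method: the cationic monovalent cobalt bisphosphine complex (from the CoBr2 complex by Zn reduction and bromide abstraction by the sodium borate) binds 3 and 4 and couples them oxidatively to a trivalent cobaltacyclopentene, most likely with the aryl-bearing carbon on cobalt so that C7'–C8' forms first; C(sp2)–C(sp3) reductive elimination then forms C7–C8 and closes the four-membered ring in a formal [2+2] mode. The closest known reaction type is the cationic cobalt-catalysed enantioselective [2+2] cycloaddition of alkynes with alkenes (with a gold-catalysed counterpart for terminal arylalkynes), which has not been shown for a terminal arylalkyne with a simple acyclic cis-1,2-dialkylethylene. The cis relation of the two new stereocentres (ring C3 and C4, the later C8' and C8) is inherited from the Z geometry of 4, because both bonds form on one face of the alkene and no rotation is possible inside the metallacycle. Their absolute configuration is set by the C2-symmetric bisphosphine, which must decide whether the methyl pair lies above or below the metallacycle plane for the single alkyne orientation imposed by the strongly different aryl and hydrogen termini; the symmetric alkene removes any regiochemical question. The step needs cross-cycloaddition to win over alkyne cyclotrimerisation and enyne formation, reductive elimination to win over β-hydride elimination to open-chain dienes, and no cis/trans isomerisation of 4; the large excess of alkene, the low stationary alkyne concentration and the electron-poor cationic metal are relied on for this.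

Step 4
Reactants: 5 {4-[(3S,4S)-3,4-dimethylcyclobut-1-en-1-yl]-2-methoxyphenoxy}triisopropylsilane
Product: 7 (1RS,2S,3R)-1-[3-methoxy-4-(triisopropylsilyloxy)phenyl]-2,3-dimethylbutane-1,4-diol (both C1 epimers), via ozonide 6 (not isolated)
Conditions: O3 (about 1 equiv., as a saturated CH2Cl2 solution), CH2Cl2, −78 °C; then NaBH4, MeOH, −78 °C → rt
Reagents that add atoms: ozone, [O-][O+]=O
Why: Criegee ozonolysis with borohydride work-up, in which the strained styrenyl double bond takes up ozone far faster than the arene and cold hydride reduction of ozonide 6 through the carbonyl stage outruns enolisation, so C8 and C8' keep their configuration while the new C7 carbinol centre forms without control and is removed in step 5.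

Step 5
Reactants: 7 (1RS,2S,3R)-1-[3-methoxy-4-(triisopropylsilyloxy)phenyl]-2,3-dimethylbutane-1,4-diol
Product: 8 (2R,3R)-4-[3-methoxy-4-(triisopropylsilyloxy)phenyl]-2,3-dimethylbutan-1-ol
Conditions: H2 (3 atm), 10% Pd/C, EtOAc–AcOH, rt
Reagents that add atoms: none
Why: Palladium-catalysed hydrogenolysis of a benzylic C–O bond activated by the para-silyloxy and meta-methoxy donors; both C7 epimers converge, the primary alcohol and the aryl silyl ether are inert, and no cation is formed that could disturb C8.

Step 6
Reactants: 8 (2R,3R)-4-[3-methoxy-4-(triisopropylsilyloxy)phenyl]-2,3-dimethylbutan-1-ol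
Product: 9 {4-[(2R,3R)-4-iodo-2,3-dimethylbutyl]-2-methoxyphenoxy}triisopropylsilane
Conditions: I2, PPh3, imidazole, CH2Cl2, 0 °C → rt
Reagents that add atoms: iodine, II
Why: Appel iodination (SN2 displacement of the alkoxyphosphonium at the non-stereogenic CH2 carbon), which leaves the adjacent C8' stereocentre and the silyl ether untouched.

Step 7
Reactants: 10 4-bromo-2,6-dimethoxyphenol
Product: 11 (4-bromo-2,6-dimethoxyphenoxy)(tert-butyl)dimethylsilane
Conditions: TBSCl, imidazole, DMF, rt
Reagents that add atoms: tert-butyldimethylsilyl chloride (TBSCl), CC(C)(C)[Si](C)(C)Cl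
Why: Standard phenol O-silylation, which masks the acidic OH so that the aryl bromide can be converted to a Grignard reagent, with a group removed together with the triisopropylsilyl ether in step 9.

Step 8
Reactants: 11 (4-bromo-2,6-dimethoxyphenoxy)(tert-butyl)dimethylsilane and 9 {4-[(2R,3R)-4-iodo-2,3-dimethylbutyl]-2-methoxyphenoxy}triisopropylsilane
Product: 13 tert-butyl{4-[(2S,3R)-4-(3-methoxy-4-triisopropylsilyloxyphenyl)-2,3-dimethylbutyl]-2,6-dimethoxyphenoxy}dimethylsilane, via Grignard reagent 12 (not isolated)
Conditions: 11, Mg, THF, reflux; then 9, Li2CuCl4 (5 mol%), NMP, THF, 0 °C → rt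
Reagents that add atoms: none
Why: Kochi-type copper-catalysed cross-coupling of an aryl Grignard reagent with a primary alkyl iodide (arylcuprate displacement at CH2–I, then reductive elimination); the reacting carbon is not stereogenic, C8' next to it is not touched, and both aryl silyl ethers tolerate the Grignard reagent.

Step 9
Reactants: 13 tert-butyl{4-[(2S,3R)-4-(3-methoxy-4-triisopropylsilyloxyphenyl)-2,3-dimethylbutyl]-2,6-dimethoxyphenoxy}dimethylsilane
Product: 14 4-[(2S,3R)-4-(4-hydroxy-3-methoxyphenyl)-2,3-dimethylbutyl]-2,6-dimethoxyphenol (target)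
Conditions: TBAF (2.5 equiv.), AcOH, THF, 0 °C → rt
Reagents that add atoms: none
Why: Fluoride-driven cleavage of both aryl silyl ethers (Si–F bond formation), buffered with acetic acid to protect the electron-rich phenoxides from air oxidation; no stereocentre is involved.

**Compound list**

1 | vanillin (4-hydroxy-3-methoxybenzaldehyde) | COc1cc(C=O)ccc1O | starting material
2 | 3-methoxy-4-(triisopropylsilyloxy)benzaldehyde | COc1cc(C=O)ccc1O[Si](C(C)C)(C(C)C)C(C)C | intermediate
3 | (4-ethynyl-2-methoxyphenoxy)triisopropylsilane | COc1cc(C#C)ccc1O[Si](C(C)C)(C(C)C)C(C)C | intermediate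
4 | (Z)-but-2-ene | C/C=C\C | starting material
5 | {4-[(3S,4S)-3,4-dimethylcyclobut-1-en-1-yl]-2-methoxyphenoxy}triisopropylsilane (cis-dimethyl) | COc1cc(C2=C[C@H](C)[C@@H]2C)ccc1O[Si](C(C)C)(C(C)C)C(C)C | intermediate
6 | ozonide: 1-[3-methoxy-4-(triisopropylsilyloxy)phenyl]-cis-5,6-dimethyl-2,3,7-trioxabicyclo[2.2.1]heptane (methyl-bearing carbons as in 5, bridgeheads unassigned) | COc1cc(C23OOC(O2)[C@H](C)[C@@H]3C)ccc1O[Si](C(C)C)(C(C)C)C(C)C | intermediate (not isolated)
7 | (1RS,2S,3R)-1-[3-methoxy-4-(triisopropylsilyloxy)phenyl]-2,3-dimethylbutane-1,4-diol | COc1cc(C(O)[C@@H](C)[C@@H](C)CO)ccc1O[Si](C(C)C)(C(C)C)C(C)C | intermediate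
8 | (2R,3R)-4-[3-methoxy-4-(triisopropylsilyloxy)phenyl]-2,3-dimethylbutan-1-ol | COc1cc(C[C@@H](C)[C@@H](C)CO)ccc1O[Si](C(C)C)(C(C)C)C(C)C | intermediate
9 | {4-[(2R,3R)-4-iodo-2,3-dimethylbutyl]-2-methoxyphenoxy}triisopropylsilane | COc1cc(C[C@@H](C)[C@@H](C)CI)ccc1O[Si](C(C)C)(C(C)C)C(C)C | intermediate
10 | 4-bromo-2,6-dimethoxyphenol | COc1cc(Br)cc(OC)c1O | starting material
11 | (4-bromo-2,6-dimethoxyphenoxy)(tert-butyl)dimethylsilane | COc1cc(Br)cc(OC)c1O[Si](C)(C)C(C)(C)C | intermediate
12 | [4-(tert-butyldimethylsilyloxy)-3,5-dimethoxyphenyl]magnesium bromide | COc1cc([Mg]Br)cc(OC)c1O[Si](C)(C)C(C)(C)C | intermediate (not isolated)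
13 | tert-butyl{4-[(2S,3R)-4-(3-methoxy-4-triisopropylsilyloxyphenyl)-2,3-dimethylbutyl]-2,6-dimethoxyphenoxy}dimethylsilane | COc1cc(C[C@@H](C)[C@@H](C)Cc2cc(OC)c(O[Si](C)(C)C(C)(C)C)c(OC)c2)ccc1O[Si](C(C)C)(C(C)C)C(C)C | intermediate
14 | 4-[(2S,3R)-4-(4-hydroxy-3-methoxyphenyl)-2,3-dimethylbutyl]-2,6-dimethoxyphenol | COc1cc(C[C@@H](C)[C@@H](C)Cc2cc(OC)c(O)c(OC)c2)ccc1O | target

**Step count**

Total step count: 9. Longest linear sequence: 8 steps (steps 1–6, 8 and 9, from vanillin 1); step 7 is the one-step side branch.

**Steps most likely to fail**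

Step 3 (proposed new method). What may go wrong: self-oligomerisation of the terminal alkyne (cyclotrimerisation, enyne formation) outrunning the cross-cycloaddition; β-hydride elimination from the cobaltacycle to open-chain dienes; cobalt hydride isomerising the cis-alkene; or weak discrimination between the two mirror-image ways of docking the alkene. Fallback (known chemistry, no cycloaddition): the meso-type C4 chain is taken from a meso compound and desymmetrised enzymatically. It sets out from Grignard reagent 12 and comes back at 13. Commercial meso-2,3-dimethylsuccinic acid is reduced with LiAlH4 to meso-2,3-dimethylbutane-1,4-diol F1. Lipase-catalysed monoacetylation with vinyl acetate (Pseudomonas fluorescens lipase) should give (2S,3R)-4-hydroxy-2,3-dimethylbutyl acetate F2; should the enzyme deliver the antipode, the two aryl groups are attached in the opposite order. Appel iodination gives (2S,3R)-4-iodo-2,3-dimethylbutyl acetate F3, and Li2CuCl4-catalysed coupling with 12 at low temperature gives (2S,3S)-4-[4-(tert-butyldimethylsilyloxy)-3,5-dimethoxyphenyl]-2,3-dimethylbutyl acetate F4. DIBAL cleaves the acetate to (2S,3S)-4-[4-(tert-butyldimethylsilyloxy)-3,5-dimethoxyphenyl]-2,3-dimethylbutan-1-ol F5, and a second Appel iodination gives tert-butyl{4-[(2S,3S)-4-iodo-2,3-dimethylbutyl]-2,6-dimethoxyphenoxy}dimethylsilane F6. Purchased 4-bromo-2-methoxyphenol is silylated (TIPSCl, imidazole) to (4-bromo-2-methoxyphenoxy)triisopropylsilane F7, converted with Mg into [3-methoxy-4-(triisopropylsilyloxy)phenyl]magnesium bromide F8, and coupled with F6 under Li2CuCl4 to give 13, which is desilylated as in step 9.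

Step 8. What may go wrong: iodine–magnesium exchange, reduction or elimination at the β-branched primary iodide, and biaryl formation from the Grignard reagent, in place of C(sp2)–C(sp3) bond formation. Fallback: reversal of polarity to a Negishi coupling. It sets out from iodide 9 and bromide 11 and comes back at 13. Zinc insertion (Zn dust, LiCl, THF, 40 °C) converts 9 into {(2R,3R)-4-[3-methoxy-4-(triisopropylsilyloxy)phenyl]-2,3-dimethylbutyl}zinc iodide F9, which is coupled with 11 under Pd(OAc)2/SPhos (zerovalent palladium formed in the flask) in THF at 50 °C.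

Step 5. What may go wrong: slow cleavage of the secondary benzylic C–O bond on the palladium surface, so that the diol is returned or merely cyclised. Fallback: ionic hydrogenation in place of surface hydrogenolysis. It sets out from diol 7 and comes back at 8. Et3SiH and BF3·OEt2 in CH2Cl2 (−78 → −20 °C) ionise the C7–OH bond, and the benzylic cation takes hydride from the silane. If the primary hydroxyl traps the cation first, (3S,4R)-2-[3-methoxy-4-(triisopropylsilyloxy)phenyl]-3,4-dimethyltetrahydrofuran F10 forms and is reopened reductively at the same benzylic C–O bond under the same conditions, so both paths end at 8. No second arene is present at this stage, so Friedel–Crafts closure cannot interfere.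

**Further compounds**

F1 | step 3 | meso-2,3-dimethylbutane-1,4-diol | OC[C@@H](C)[C@@H](C)CO
F2 | step 3 | (2S,3R)-4-hydroxy-2,3-dimethylbutyl acetate | CC(=O)OC[C@@H](C)[C@@H](C)CO
F3 | step 3 | (2S,3R)-4-iodo-2,3-dimethylbutyl acetate | CC(=O)OC[C@@H](C)[C@@H](C)CI
F4 | step 3 | (2S,3S)-4-[4-(tert-butyldimethylsilyloxy)-3,5-dimethoxyphenyl]-2,3-dimethylbutyl acetate | CC(=O)OC[C@@H](C)[C@@H](C)Cc1cc(OC)c(O[Si](C)(C)C(C)(C)C)c(OC)c1
F5 | step 3 | (2S,3S)-4-[4-(tert-butyldimethylsilyloxy)-3,5-dimethoxyphenyl]-2,3-dimethylbutan-1-ol | OC[C@@H](C)[C@@H](C)Cc1cc(OC)c(O[Si](C)(C)C(C)(C)C)c(OC)c1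
F6 | step 3 | tert-butyl{4-[(2S,3S)-4-iodo-2,3-dimethylbutyl]-2,6-dimethoxyphenoxy}dimethylsilane | IC[C@@H](C)[C@@H](C)Cc1cc(OC)c(O[Si](C)(C)C(C)(C)C)c(OC)c1
F7 | step 3 | (4-bromo-2-methoxyphenoxy)triisopropylsilane | COc1cc(Br)ccc1O[Si](C(C)C)(C(C)C)C(C)C
F8 | step 3 | [3-methoxy-4-(triisopropylsilyloxy)phenyl]magnesium bromide | COc1cc([Mg]Br)ccc1O[Si](C(C)C)(C(C)C)C(C)C
F9 | step 8 | {(2R,3R)-4-[3-methoxy-4-(triisopropylsilyloxy)phenyl]-2,3-dimethylbutyl}zinc iodide | COc1cc(C[C@@H](C)[C@@H](C)C[Zn]I)ccc1O[Si](C(C)C)(C(C)C)C(C)C
F10 | step 5 | (3S,4R)-2-[3-methoxy-4-(triisopropylsilyloxy)phenyl]-3,4-dimethyltetrahydrofuran (C2 epimers) | COc1cc(C2OC[C@H](C)[C@@H]2C)ccc1O[Si](C(C)C)(C(C)C)C(C)C
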